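**Retrosynthetic overview**
- The strategy rests on C2 of the chroman-4-one. It is a fully substituted carbon bound to O1, a methyl group, the C3H2–C4(=O) arm and a 4-hydroxy-4-methylpentyl chain. Read as vinyl plus hydrated prenyl, the O1–C2 unit is a tertiary aryl linalyl ether.
- Last operations: release of the C6 phenol from its MOM ether and Markovnikov hydration of the prenyl alkene to the tertiary alcohol.
- Pyranone ring: the C4–C4a bond is made by Parham cyclisation of an aryl iodide onto a Weinreb amide, whose two carbons (C3, C4) come from the vinyl group by hydroboration and oxidation.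
- O1–C2 bond and the only stereocentre: palladium-catalysed asymmetric branched allylic etherification of 5-bromo-2-iodo-4-(methoxymethoxy)phenol with geranyl methyl carbonate.
- Ring order: the benzene ring is bought (3-bromo-4-hydroxybenzaldehyde, then Dakin-type oxidation and ortho-iodination), the ether bond is formed next, and the pyranone ring is closed afterwards.

Key step: step 6

Assumption: the (R,R)-DACH-phenyl ligand is taken to give the (R)-ether from the E-carbonate; the sense is to be confirmed on the first run, and if it is opposite the (S,S)-ligand is used with no other change.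

Step 1
Reactants: 1 3-bromo-4-hydroxybenzaldehyde
Product: 2 3-bromo-4-(methoxymethoxy)benzaldehyde
Conditions: MOMCl, K2CO3, DMF, 0 °C to rt
Reagents that add atoms: chloromethyl methyl ether, COCCl
Why: Williamson-type O-alkylation of the acidic para-formyl phenoxide gives the MOM acetal, which masks the later C6 hydroxyl through the basic, oxidative and organometallic steps.

Step 2
Reactants: 2 3-bromo-4-(methoxymethoxy)benzaldehyde
Product: 3 3-bromo-4-(methoxymethoxy)phenyl formate
Conditions: mCPBA, CH2Cl2, 0 °C to rt
Reagents that add atoms: meta-chloroperbenzoic acid, O=C(OO)c1cccc(Cl)c1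
Why: Baeyer–Villiger oxidation of a para-alkoxybenzaldehyde proceeds with aryl migration in the Criegee intermediate (Dakin-type outcome), so the ring carbon that bore the formyl group becomes oxygen-substituted.

Step 3
Reactants: 3 3-bromo-4-(methoxymethoxy)phenyl formate
Product: 4 3-bromo-4-(methoxymethoxy)phenol
Conditions: K2CO3 (0.1 equiv), MeOH, 0 °C
Reagents that add atoms: none
Why: Base-catalysed transesterification of the aryl formate with methanol frees the phenol as methyl formate leaves, and the MOM acetal is inert to these conditions.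

Step 4
Reactants: 4 3-bromo-4-(methoxymethoxy)phenol
Product: 5 5-bromo-2-iodo-4-(methoxymethoxy)phenol
Conditions: NIS (1.0 equiv), DMF, 0 °C, dark
Reagents that add atoms: N-iodosuccinimide, O=C1CCC(=O)N1I
Why: Electrophilic aromatic iodination is directed ortho to the free hydroxyl, the strongest donor, and should go to the open site para to bromine and not the crowded site between OH and Br, while the neutral medium keeps the MOM group.

Step 5
Reactants: 6 geraniol (E isomer)
Product: 7 geranyl methyl carbonate, (E)-3,7-dimethylocta-2,6-dien-1-yl methyl carbonate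
Conditions: ClCO2Me, pyridine, CH2Cl2, 0 °C
Reagents that add atoms: methyl chloroformate, COC(Cl)=O
Why: Acylation of the primary allylic alcohol with a chloroformate installs the carbonate leaving group without touching the E geometry, so geraniol checked free of nerol gives geometrically pure 7.

Step 6
Reactants: 5 5-bromo-2-iodo-4-(methoxymethoxy)phenol; 7 geranyl methyl carbonate
Product: 8 (R)-linalyl ether of 5, 1-bromo-5-{[(3R)-3,7-dimethylocta-1,6-dien-3-yl]oxy}-4-iodo-2-(methoxymethoxy)benzene
Conditions: Pd2(dba)3·CHCl3 (2 mol%), (R,R)-DACH-phenyl Trost ligand N,N'-[(1R,2R)-cyclohexane-1,2-diyl]bis[2-(diphenylphosphanyl)benzamide] (6 mol%), degassed CH2Cl2, 0 °C to rt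
Reagents that add atoms: none
Why: Zerovalent palladium ionises carbonate 7 with loss of CO2 to a syn-configured pi-geranyl palladium cation and methoxide, the methoxide deprotonates phenol 5, and the phenoxide adds on the face opposite the metal to the methyl-bearing allyl terminus, forming the O1–C2 bond of the later chromanone. The closest known reaction type is the Tsuji–Trost asymmetric allylic O-alkylation of phenols with geranyl-type carbonates, which gives tertiary aryl allyl ethers. No ring is closed here; the pyranone ring follows in step 11. The single stereocentre C2 is set by the chiral pocket of the DACH-phenyl bisphosphine on palladium, which selects one enantioface of the allyl terminus of the E-configured substrate. The step needs branched over linear regioselectivity, one enantioface, and ionisation of the carbonate in preference to oxidative addition into the C–I or C–Br bond: the ligand steers the nucleophile to the more substituted, more electrophilic terminus, geometrically pure 7 excludes the antipode that the Z isomer would give, and an allyl carbonate ionises far faster than an aryl halide adds at or below room temperature. The reaction should be stopped at full conversion of 5 and worked up cold, since 8 can re-ionise on palladium to the linear ether or undergo Claisen rearrangement on warming.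

Step 7
Reactants: 8 (R)-linalyl ether of 5
Product: 10 (3R)-3-[5-bromo-2-iodo-4-(methoxymethoxy)phenoxy]-3,7-dimethyloct-6-en-1-ol, via B-alkyl-9-BBN adduct 9 (not isolated)
Conditions: 9-BBN (1.3 equiv), THF, 0 °C to rt; then NaBO3·4H2O, H2O, rt
Reagents that add atoms: sodium perborate, [Na+].[Na+].O[B-]1(O)OO[B-](O)(O)OO1
Why: Brown hydroboration with the bulky 9-BBN places boron only on the terminal carbon of the monosubstituted vinyl group, leaving the trisubstituted alkene and the C–I bond alone, and perborate oxidises the C–B bond to the primary alcohol without disturbing C2.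

Step 8
Reactants: 10 (3R)-3-[5-bromo-2-iodo-4-(methoxymethoxy)phenoxy]-3,7-dimethyloct-6-en-1-ol
Product: 11 (3R)-3-[5-bromo-2-iodo-4-(methoxymethoxy)phenoxy]-3,7-dimethyloct-6-enal
Conditions: Dess–Martin periodinane, NaHCO3, CH2Cl2, 0 °C; crude product used at once
Reagents that add atoms: none
Why: Dess–Martin oxidation under bicarbonate buffering takes the primary alcohol to the aldehyde without acid or amine base, so the beta-aryloxy aldehyde should not be driven into E1cB loss of the phenoxide before it is oxidised further.

Step 9
Reactants: 11 (3R)-3-[5-bromo-2-iodo-4-(methoxymethoxy)phenoxy]-3,7-dimethyloct-6-enal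
Product: 12 (3R)-3-[5-bromo-2-iodo-4-(methoxymethoxy)phenoxy]-3,7-dimethyloct-6-enoic acid
Conditions: NaClO2, NaH2PO4, 2-methyl-2-butene (20 equiv), tBuOH/H2O, 0 °C to rt
Reagents that add atoms: sodium chlorite, [Na+].[O-]Cl=O
Why: Pinnick oxidation converts the aldehyde to the acid at mildly acidic pH while excess 2-methyl-2-butene traps hypochlorous acid before it can add to the prenyl alkene, and the acid is a point at which enantiomeric purity could be raised by crystallising an amine salt.

Step 10
Reactants: 12 (3R)-3-[5-bromo-2-iodo-4-(methoxymethoxy)phenoxy]-3,7-dimethyloct-6-enoic acid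
Product: 14 (3R)-3-[5-bromo-2-iodo-4-(methoxymethoxy)phenoxy]-N-methoxy-N,3,7-trimethyloct-6-enamide, via acyl imidazole 13 (not isolated)
Conditions: CDI, CH2Cl2, rt; then MeNH(OMe)·HCl, rt
Reagents that add atoms: N,O-dimethylhydroxylamine hydrochloride, CNOC.Cl
Why: Activation of the acid as its acyl imidazole and aminolysis by N,O-dimethylhydroxylamine gives the Weinreb amide without added base, so the beta-aryloxy carbonyl compound is not exposed to elimination.

Step 11
Reactants: 14 (3R)-3-[5-bromo-2-iodo-4-(methoxymethoxy)phenoxy]-N-methoxy-N,3,7-trimethyloct-6-enamide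
Product: 17 (2R)-7-bromo-6-(methoxymethoxy)-2-methyl-2-(4-methylpent-3-en-1-yl)chroman-4-one, via arylmagnesium chloride 15 (not isolated), via chelated magnesium hemiaminal 16 (not isolated)
Conditions: iPrMgCl·LiCl (1.1 equiv), THF, –40 to –20 °C; then 1 M aq. HCl, –20 °C
Reagents that add atoms: none
Why: In this Parham cyclisation, iodine–magnesium exchange is much faster at the C–I bond ortho to oxygen than at C–Br, and the aryl magnesium adds 6-exo-trig to the Weinreb amide to form the C4–C4a bond as a chelated tetrahedral intermediate that releases the ketone only on cold acidic quench, so C2 is never exposed to a basic, enolisable chromanone.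

Step 12
Reactants: 17 (2R)-7-bromo-6-(methoxymethoxy)-2-methyl-2-(4-methylpent-3-en-1-yl)chroman-4-one
Product: 18 (2R)-7-bromo-2-(4-hydroxy-4-methylpentyl)-6-(methoxymethoxy)-2-methylchroman-4-one
Conditions: Co(acac)2 (20 mol%), PhSiH3, O2 (1 atm), THF, rt
Reagents that add atoms: dioxygen, O=O
Why: In the Mukaiyama hydration a cobalt hydride formed from the silane transfers a hydrogen atom to the less substituted alkene carbon, and the tertiary radical is trapped by O2 and reduced to the Markovnikov tertiary alcohol under neutral conditions that spare the ketone, the aryl bromide and C2.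

Step 13
Reactants: 18 (2R)-7-bromo-2-(4-hydroxy-4-methylpentyl)-6-(methoxymethoxy)-2-methylchroman-4-one
Product: 19 (2R)-7-bromo-6-hydroxy-2-(4-hydroxy-4-methylpentyl)-2-methylchroman-4-one (CNP0351288.2)
Conditions: 1 M aq. HCl/MeOH (1:4), rt
Reagents that add atoms: none
Why: Acid-catalysed acetal exchange of the aryl MOM ether with methanol releases the phenol as dimethoxymethane at room temperature, mild enough for the tertiary alcohol and free of the base or heat that would open the chromanone by retro-oxa-Michael reaction and racemise C2.

**Compound list**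
1 | 3-bromo-4-hydroxybenzaldehyde | O=Cc1ccc(O)c(Br)c1 | starting material
2 | 3-bromo-4-(methoxymethoxy)benzaldehyde | O=Cc1ccc(OCOC)c(Br)c1 | intermediate
3 | 3-bromo-4-(methoxymethoxy)phenyl formate | O=COc1ccc(OCOC)c(Br)c1 | intermediate
4 | 3-bromo-4-(methoxymethoxy)phenol | Oc1ccc(OCOC)c(Br)c1 | intermediate
5 | 5-bromo-2-iodo-4-(methoxymethoxy)phenol | Oc1cc(Br)c(OCOC)cc1I | intermediate
6 | geraniol, (E)-3,7-dimethylocta-2,6-dien-1-ol | CC(C)=CCC/C(C)=C/CO | starting material
7 | geranyl methyl carbonate | CC(C)=CCC/C(C)=C/COC(=O)OC | intermediate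
8 | 1-bromo-5-{[(3R)-3,7-dimethylocta-1,6-dien-3-yl]oxy}-4-iodo-2-(methoxymethoxy)benzene | CC(C)=CCC[C@](Oc1cc(Br)c(OCOC)cc1I)(C)C=C | intermediate
9 | B-alkyl-9-BBN adduct of 8 (boron on the former terminal vinyl carbon) | CC(C)=CCC[C@](Oc1cc(Br)c(OCOC)cc1I)(C)CCB1C2CCCC1CCC2 | intermediate (not isolated)
10 | (3R)-3-[5-bromo-2-iodo-4-(methoxymethoxy)phenoxy]-3,7-dimethyloct-6-en-1-ol | CC(C)=CCC[C@](Oc1cc(Br)c(OCOC)cc1I)(C)CCO | intermediate
11 | (3R)-3-[5-bromo-2-iodo-4-(methoxymethoxy)phenoxy]-3,7-dimethyloct-6-enal | CC(C)=CCC[C@](Oc1cc(Br)c(OCOC)cc1I)(C)CC=O | intermediate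
12 | (3R)-3-[5-bromo-2-iodo-4-(methoxymethoxy)phenoxy]-3,7-dimethyloct-6-enoic acid | CC(C)=CCC[C@](Oc1cc(Br)c(OCOC)cc1I)(C)CC(=O)O | intermediate
13 | acyl imidazole of 12, (3R)-3-[5-bromo-2-iodo-4-(methoxymethoxy)phenoxy]-1-(imidazol-1-yl)-3,7-dimethyloct-6-en-1-one | CC(C)=CCC[C@](Oc1cc(Br)c(OCOC)cc1I)(C)CC(=O)n1ccnc1 | intermediate (not isolated)
14 | (3R)-3-[5-bromo-2-iodo-4-(methoxymethoxy)phenoxy]-N-methoxy-N,3,7-trimethyloct-6-enamide | CC(C)=CCC[C@](Oc1cc(Br)c(OCOC)cc1I)(C)CC(=O)N(C)OC | intermediate
15 | arylmagnesium chloride from 14 (MgCl in place of iodine) | CC(C)=CCC[C@](Oc1cc(Br)c(OCOC)cc1[Mg]Cl)(C)CC(=O)N(C)OC | intermediate (not isolated)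
16 | chloromagnesium alkoxide of (2R)-7-bromo-4-[methoxy(methyl)amino]-6-(methoxymethoxy)-2-methyl-2-(4-methylpent-3-en-1-yl)chroman-4-ol (both C4 epimers) | CC(C)=CCC[C@]1(C)CC(O[Mg]Cl)(N(C)OC)c2cc(OCOC)c(Br)cc2O1 | intermediate (not isolated)
17 | (2R)-7-bromo-6-(methoxymethoxy)-2-methyl-2-(4-methylpent-3-en-1-yl)chroman-4-one | CC(C)=CCC[C@]1(C)CC(=O)c2cc(OCOC)c(Br)cc2O1 | intermediate
18 | (2R)-7-bromo-2-(4-hydroxy-4-methylpentyl)-6-(methoxymethoxy)-2-methylchroman-4-one | CC(C)(O)CCC[C@]1(C)CC(=O)c2cc(OCOC)c(Br)cc2O1 | intermediate
19 | (2R)-7-bromo-6-hydroxy-2-(4-hydroxy-4-methylpentyl)-2-methylchroman-4-one | CC(C)(O)CCC[C@]1(C)CC(=O)c2cc(O)c(Br)cc2O1 | target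

**Total step count:** 13

**Longest linear sequence:** 12 steps (1 to 19 through steps 1–4 and 6–13; the geraniol branch joins at step 6 after one step).

**Three steps most likely to fail**

Step 6. The phenoxide may attack the unsubstituted allyl terminus and give the linear geranyl ether. The hindered ortho-iodophenol may be delivered with poor enantioface selectivity. Palladium may also re-ionise the product ether and erode both selectivities with time. The fallback gives up the catalytic etherification and builds the pyranone ring by condensation, with resolution of the racemate. It sets out from 5. Stille coupling at the C–I bond with tributyl(1-ethoxyvinyl)stannane (Pd(PPh3)4, toluene, 80 °C) should give 5-bromo-2-(1-ethoxyvinyl)-4-(methoxymethoxy)phenol F1. Brief treatment with cold dilute HCl in THF should hydrolyse the enol ether, and not the MOM acetal, to 1-[4-bromo-2-hydroxy-5-(methoxymethoxy)phenyl]ethan-1-one F2. Kabbe condensation of F2 with 6-methylhept-5-en-2-one and pyrrolidine in refluxing ethanol should give racemic 7-bromo-6-(methoxymethoxy)-2-methyl-2-(4-methylpent-3-en-1-yl)chroman-4-one F3. Preparative chromatography on a chiral stationary phase then separates the (R)-enantiomer from the (S)-configured chromanone F4, which is set aside. The fallback comes back to the route at 17.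

Step 11. The amide may be deprotonated alpha to the carbonyl by the isopropyl or the aryl magnesium species, followed by E1cB loss of the aryloxide. The aryl magnesium may be protonated before it cyclises. A slow exchange may let the isopropyl reagent add to the amide. The fallback replaces the anionic acylation by a chromium-mediated carbonyl addition and sets out from aldehyde 11. Intramolecular Nozaki–Hiyama–Kishi reaction (CrCl2, catalytic NiCl2, DMF, rt), which engages the C–I bond and leaves C–Br, should give (2R)-7-bromo-6-(methoxymethoxy)-2-methyl-2-(4-methylpent-3-en-1-yl)chroman-4-ol F5 as a mixture of C4 epimers. Dess–Martin oxidation of the benzylic alcohol (NaHCO3, CH2Cl2, 0 °C) should then give the ketone. The fallback comes back to the route at 17.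

Step 8. The beta-aryloxy aldehyde may lose the phenoxide by enolisation and E1cB elimination (retro-oxa-Michael reaction) during oxidation or handling. The fallback avoids any beta-aryloxy aldehyde by closing the ring at the alkane oxidation level and sets out from 8. Hydroboration with 9-BBN gives 9 as in step 7. Instead of oxidation, PdCl2(dppf) and aqueous K3PO4 are added (THF/DMF, 50 °C), so that intramolecular B-alkyl Suzuki–Miyaura coupling at the C–I bond should give (2R)-7-bromo-6-(methoxymethoxy)-2-methyl-2-(4-methylpent-3-en-1-yl)chromane F6. Mukaiyama hydration under the conditions of step 12 should give 5-[(2R)-7-bromo-6-(methoxymethoxy)-2-methylchroman-2-yl]-2-methylpentan-2-ol F7. Benzylic oxidation of C4 (tBuOOH, catalytic CrO3, CH2Cl2, rt) should then install the ketone. The fallback comes back to the route at 18.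

**Further compounds**
F1 | step 6 | 5-bromo-2-(1-ethoxyvinyl)-4-(methoxymethoxy)phenol | C=C(OCC)c1cc(OCOC)c(Br)cc1O
F2 | step 6 | 1-[4-bromo-2-hydroxy-5-(methoxymethoxy)phenyl]ethan-1-one | CC(=O)c1cc(OCOC)c(Br)cc1O
F3 | step 6 | racemic 7-bromo-6-(methoxymethoxy)-2-methyl-2-(4-methylpent-3-en-1-yl)chroman-4-one | CC(C)=CCCC1(C)CC(=O)c2cc(OCOC)c(Br)cc2O1
F4 | step 6 | (2S)-7-bromo-6-(methoxymethoxy)-2-methyl-2-(4-methylpent-3-en-1-yl)chroman-4-one | CC(C)=CCC[C@@]1(C)CC(=O)c2cc(OCOC)c(Br)cc2O1
F5 | step 11 | (2R)-7-bromo-6-(methoxymethoxy)-2-methyl-2-(4-methylpent-3-en-1-yl)chroman-4-ol (C4 epimers) | CC(C)=CCC[C@]1(C)CC(O)c2cc(OCOC)c(Br)cc2O1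
F6 | step 8 | (2R)-7-bromo-6-(methoxymethoxy)-2-methyl-2-(4-methylpent-3-en-1-yl)chromane | CC(C)=CCC[C@]1(C)CCc2cc(OCOC)c(Br)cc2O1
F7 | step 8 | 5-[(2R)-7-bromo-6-(methoxymethoxy)-2-methylchroman-2-yl]-2-methylpentan-2-ol | CC(C)(O)CCC[C@]1(C)CCc2cc(OCOC)c(Br)cc2O1
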